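Atom labels follow the cadinane skeleton (ring fusion C1/C6, acrylate on C7, acyloxy on C8, methylene on C10). Ring A is disconnected across C1–C10 and C6–C7, which a palladium-catalysed diene carboannulation should form in one operation: the vinyl bromide (C10) of a 2-bromoallyl keto diester adds to the free terminus of a ring-B cyclohexadienyl ether, and the allyl-palladium is closed anti by the dienolate carbon C7. This exploits that C10 is a vinylic carbon next to ring-fusion C1, that C7 lies alpha to the C8 oxygen, and that C4=C5 is what the diene leaves behind. It sets the trans fusion and unveils the C11=C13 acrylate; glyceraldehyde acetonide supplies the side chain.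

Key step: step 5

Remark: 3-bromobut-3-enoic acid, tert-butyl pyruvate and cyclohexa-1,3-diene-1-carbaldehyde are taken as purchasable; locants inside compound names follow IUPAC rules, not the cadinane labels.

Step 1
Reactants: 1 cyclohexa-1,3-diene-1-carbaldehyde
Product: 2 (cyclohexa-1,3-dien-1-yl)methanol
Conditions: NaBH4, CeCl3·7H2O, MeOH, 0 °C
Reagents that add atoms: none
Why: Luche reduction delivers hydride 1,2 to the dienal carbonyl and leaves the conjugated diene untouched; no stereocentre is formed.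

Step 2
Reactants: 2 (cyclohexa-1,3-dien-1-yl)methanol
Product: 3 1-[(trityloxy)methyl]cyclohexa-1,3-diene
Conditions: TrCl, Et3N, DMAP (cat.), CH2Cl2, rt
Reagents that add atoms: trityl chloride ClC(c1ccccc1)(c1ccccc1)c1ccccc1
Why: Tritylation of the primary allylic alcohol (SN1-type etherification) should give an ether that is inert to zerovalent palladium, fluoride and hydride and is removed in the final acid step.

Step 3
Reactants: 4 3-bromobut-3-enoic acid; 5 Meldrum's acid (2,2-dimethyl-1,3-dioxane-4,6-dione)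
Product: 7 2-(trimethylsilyl)ethyl 5-bromo-3-oxohex-5-enoate, via acyl Meldrum's acid 6 (not isolated)
Conditions: DCC, DMAP, CH2Cl2, 0 °C to rt; filtration; then Me3SiCH2CH2OH, toluene, 80 °C
Reagents that add atoms: 2-(trimethylsilyl)ethanol C[Si](C)(C)CCO
Why: DCC-mediated C-acylation of Meldrum's acid, then thermal loss of acetone and CO2 from 6, gives an acylketene that the silyl alcohol traps as the beta-keto ester (Meldrum's acid route), which places C7 between the C8 ketone and a removable ester; no stereocentre is formed.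

Step 4
Reactants: 7 2-(trimethylsilyl)ethyl 5-bromo-3-oxohex-5-enoate; 8 tert-butyl 2-oxopropanoate
Product: 9 4-tert-butyl 1-[2-(trimethylsilyl)ethyl] 2-(3-bromobut-3-enoyl)-3-methylbut-2-enedioate (E/Z mixture)
Conditions: TiCl4, pyridine, THF, 0 °C to rt
Reagents that add atoms: none
Why: Knoevenagel condensation of the doubly activated methylene C7 with the electrophilic ketone of the pyruvate should give the tetrasubstituted alkylidene, in which C13 is a gamma-methyl group acidified by both C7 carbonyls; the alkene geometry is immaterial because both isomers give the same dienolate.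

Step 5
Reactants: 9 4-tert-butyl 1-[2-(trimethylsilyl)ethyl] 2-(3-bromobut-3-enoyl)-3-methylbut-2-enedioate; 3 1-[(trityloxy)methyl]cyclohexa-1,3-diene
Product: 11 2-(trimethylsilyl)ethyl (4aS,8aS)-1-[3-(tert-butoxy)-3-oxoprop-1-en-2-yl]-4-methylidene-2-oxo-7-[(trityloxy)methyl]-1,2,3,4,4a,5,6,8a-octahydronaphthalene-1-carboxylate (both C1 epimers), via potassium dienolate 10 (not isolated)
Conditions: K2CO3 (1.1 equiv), DMF, rt, 30 min; then 3 (2 equiv), Pd2(dba)3 (2.5 mol %), BINOL-derived phosphoramidite ligand (single enantiomer, 10 mol %), 40 °C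
Reagents that add atoms: none
Why: Oxidative addition of zerovalent palladium into the C10–Br bond of dienolate 10 gives a vinyl-palladium species that inserts the C1=C6 bond of diene 3 syn (vinyl to the unsubstituted terminus C1), so that an η3-allyl-palladium spanning C6–C5–C4 results with palladium on the face of the new C1–C10 bond; the soft dienolate carbon C7 then attacks C6 from the face opposite to palladium and closes ring A as a six-membered ring (6-exo allylic alkylation), which is the Larock carboannulation of 1,3-dienes by vinylic halides that carry a stabilised carbanion (Heck insertion followed by Tsuji–Trost closure). C1 is set in the enantio-determining insertion by the chiral phosphoramidite on palladium, C6 follows stereospecifically from the anti attack (trans ring fusion), and both C7 epimers are carried on because C7 is reset in step 6. The step needs insertion at C1 and not at the substituted terminus C4, closure at C6 and not at C4, and C- over O-alkylation; the CH2OTr group on C4, the six-membered versus bridged eight-membered ring and the reversibility of O-allylation under zerovalent palladium should secure these. Because the acrylate C11=C13 bond exists only after C7 has reacted (before that the fragment is the tetrasubstituted C7=C11 alkylidene or its delocalised anion), the vinyl-palladium has no 5-exo Heck pathway within its own fragment. The near-stoichiometric carbonate is consumed in forming 10, so little base is left to move the C10 methylene into conjugation with the C8 ketone. The ligand antipode that delivers the 4aS,8aS series is to be fixed in an initial pair of runs with both enantiomers of the ligand.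

Step 6
Reactants: 11 2-(trimethylsilyl)ethyl (4aS,8aS)-1-[3-(tert-butoxy)-3-oxoprop-1-en-2-yl]-4-methylidene-2-oxo-7-[(trityloxy)methyl]-1,2,3,4,4a,5,6,8a-octahydronaphthalene-1-carboxylate
Product: 13 tert-butyl 2-[(1S,4aS,8aS)-4-methylidene-2-oxo-7-[(trityloxy)methyl]-1,2,3,4,4a,5,6,8a-octahydronaphthalen-1-yl]prop-2-enoate, via beta-keto acid 12 (not isolated)
Conditions: TBAF, AcOH, THF, 0 °C to rt
Reagents that add atoms: none
Why: Fluoride-induced cleavage of the 2-(trimethylsilyl)ethyl ester (attack at silicon, loss of ethene) gives the beta-keto acid, which decarboxylates through its enol in the acetic acid buffer; ketonisation by axial protonation of C7 should place the acrylate arm equatorial, trans to C5 on C6 (also the thermodynamic epimer), and the buffered medium should not move the C10 methylene into conjugation.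

Step 7
Reactants: 13 tert-butyl 2-[(1S,4aS,8aS)-4-methylidene-2-oxo-7-[(trityloxy)methyl]-1,2,3,4,4a,5,6,8a-octahydronaphthalen-1-yl]prop-2-enoate
Product: 14 tert-butyl 2-[(1S,2R,4aS,8aS)-2-hydroxy-4-methylidene-7-[(trityloxy)methyl]-1,2,3,4,4a,5,6,8a-octahydronaphthalen-1-yl]prop-2-enoate
Conditions: NaBH4, CeCl3·7H2O, MeOH, −78 °C
Reagents that add atoms: none
Why: In this Luche reduction the small hydride should attack the C8 ketone of the trans-decalin chair axially (C10 is sp2, so that trajectory is open), which gives the equatorial 8R alcohol trans to the C7 arm, while CeCl3 suppresses conjugate reduction of the acrylate and the tert-butyl ester resists lactonisation.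

Step 8
Reactants: 15 (R)-2,2-dimethyl-1,3-dioxolane-4-carbaldehyde
Product: 16 (S)-4-ethynyl-2,2-dimethyl-1,3-dioxolane
Conditions: dimethyl (1-diazo-2-oxopropyl)phosphonate, K2CO3, MeOH, 0 °C to rt
Reagents that add atoms: dimethyl (1-diazo-2-oxopropyl)phosphonate CC(=O)C(=[N+]=[N-])P(=O)(OC)OC
Why: Ohira–Bestmann alkynylation: methanolysis of the reagent gives the diazomethylphosphonate anion, which converts the aldehyde into the terminal alkyne under mild carbonate conditions, so the chiral-pool stereocentre is kept (R becomes S only through the priority rules).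

Step 9
Reactants: 16 (S)-4-ethynyl-2,2-dimethyl-1,3-dioxolane
Product: 17 2-[(4S)-2,2-dimethyl-1,3-dioxolan-4-yl]prop-2-enoic acid
Conditions: Pd(OAc)2 (5 mol %), Xantphos (10 mol %), HCO2H, Ac2O (20 mol %), toluene, 80 °C
Reagents that add atoms: formic acid O=CO
Why: Palladium-catalysed Markovnikov hydrocarboxylation of the terminal alkyne with formic acid as the source of CO and hydride should place the carboxyl group on the internal carbon and give the 2-substituted acrylic acid; the stereocentre is not involved.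

Step 10
Reactants: 14 tert-butyl 2-[(1S,2R,4aS,8aS)-2-hydroxy-4-methylidene-7-[(trityloxy)methyl]-1,2,3,4,4a,5,6,8a-octahydronaphthalen-1-yl]prop-2-enoate; 17 2-[(4S)-2,2-dimethyl-1,3-dioxolan-4-yl]prop-2-enoic acid
Product: 18 (1S,2R,4aS,8aS)-1-[3-(tert-butoxy)-3-oxoprop-1-en-2-yl]-4-methylidene-7-[(trityloxy)methyl]-1,2,3,4,4a,5,6,8a-octahydronaphthalen-2-yl 2-[(4S)-2,2-dimethyl-1,3-dioxolan-4-yl]prop-2-enoate
Conditions: DCC, DMAP, CH2Cl2, 0 °C to rt
Reagents that add atoms: none
Why: Steglich esterification acylates the only free hydroxyl, the equatorial secondary C8 alcohol, with retention at C8; no stereocentre of either partner is touched.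

Step 11
Reactants: 18 (1S,2R,4aS,8aS)-1-[3-(tert-butoxy)-3-oxoprop-1-en-2-yl]-4-methylidene-7-[(trityloxy)methyl]-1,2,3,4,4a,5,6,8a-octahydronaphthalen-2-yl 2-[(4S)-2,2-dimethyl-1,3-dioxolan-4-yl]prop-2-enoate
Product: 20 2-[(1S,2R,4aS,8aS)-2-{[(3S)-3,4-dihydroxy-2-methylidenebutanoyl]oxy}-7-(hydroxymethyl)-4-methylidene-1,2,3,4,4a,5,6,8a-octahydronaphthalen-1-yl]prop-2-enoic acid, via trimethylsilyl ester 19 (not isolated)
Conditions: TMSOTf, 2,6-lutidine, CH2Cl2, 0 °C; then 1 M aq. HCl, THF, rt
Reagents that add atoms: none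
Why: TMSOTf with 2,6-lutidine converts the tert-butyl ester into the silyl ester by loss of 2-methylpropene under buffered non-protic conditions that should spare the C10 methylene, and dilute aqueous acid then hydrolyses the silyl ester, the trityl ether and the acetonide without cleaving the two acrylate esters; no stereocentre is affected.

Compound list
1 | cyclohexa-1,3-diene-1-carbaldehyde | O=CC1=CC=CCC1 | starting material
2 | (cyclohexa-1,3-dien-1-yl)methanol | OCC1=CC=CCC1 | intermediate
3 | 1-[(trityloxy)methyl]cyclohexa-1,3-diene | C1(COC(c2ccccc2)(c2ccccc2)c2ccccc2)=CC=CCC1 | intermediate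
4 | 3-bromobut-3-enoic acid | C=C(Br)CC(=O)O | starting material
5 | Meldrum's acid (2,2-dimethyl-1,3-dioxane-4,6-dione) | CC1(C)OC(=O)CC(=O)O1 | starting material
6 | 5-(3-bromobut-3-enoyl)-2,2-dimethyl-1,3-dioxane-4,6-dione | C=C(Br)CC(=O)C1C(=O)OC(C)(C)OC1=O | intermediate (not isolated)
7 | 2-(trimethylsilyl)ethyl 5-bromo-3-oxohex-5-enoate | C=C(Br)CC(=O)CC(=O)OCC[Si](C)(C)C | intermediate
8 | tert-butyl 2-oxopropanoate | CC(=O)C(=O)OC(C)(C)C | starting material
9 | 4-tert-butyl 1-[2-(trimethylsilyl)ethyl] 2-(3-bromobut-3-enoyl)-3-methylbut-2-enedioate (E/Z mixture) | C=C(Br)CC(=O)C(C(=O)OCC[Si](C)(C)C)=C(C)C(=O)OC(C)(C)C | intermediate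
10 | potassium dienolate of 9 | [K+].C=C(Br)CC([O-])=C(C(=O)OCC[Si](C)(C)C)C(=C)C(=O)OC(C)(C)C | intermediate (not isolated)
11 | 2-(trimethylsilyl)ethyl (4aS,8aS)-1-[3-(tert-butoxy)-3-oxoprop-1-en-2-yl]-4-methylidene-2-oxo-7-[(trityloxy)methyl]-1,2,3,4,4a,5,6,8a-octahydronaphthalene-1-carboxylate (both C1 epimers) | C=C(C(=O)OC(C)(C)C)C1(C(=O)OCC[Si](C)(C)C)[C@H]2C=C(COC(c3ccccc3)(c3ccccc3)c3ccccc3)CC[C@@H]2C(=C)CC1=O | intermediate
12 | (4aS,8aS)-1-[3-(tert-butoxy)-3-oxoprop-1-en-2-yl]-4-methylidene-2-oxo-7-[(trityloxy)methyl]-1,2,3,4,4a,5,6,8a-octahydronaphthalene-1-carboxylic acid | C=C(C(=O)OC(C)(C)C)C1(C(=O)O)[C@H]2C=C(COC(c3ccccc3)(c3ccccc3)c3ccccc3)CC[C@@H]2C(=C)CC1=O | intermediate (not isolated)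
13 | tert-butyl 2-[(1S,4aS,8aS)-4-methylidene-2-oxo-7-[(trityloxy)methyl]-1,2,3,4,4a,5,6,8a-octahydronaphthalen-1-yl]prop-2-enoate | C=C(C(=O)OC(C)(C)C)[C@@H]1[C@H]2C=C(COC(c3ccccc3)(c3ccccc3)c3ccccc3)CC[C@@H]2C(=C)CC1=O | intermediate
14 | tert-butyl 2-[(1S,2R,4aS,8aS)-2-hydroxy-4-methylidene-7-[(trityloxy)methyl]-1,2,3,4,4a,5,6,8a-octahydronaphthalen-1-yl]prop-2-enoate | C=C(C(=O)OC(C)(C)C)[C@@H]1[C@H]2C=C(COC(c3ccccc3)(c3ccccc3)c3ccccc3)CC[C@@H]2C(=C)C[C@H]1O | intermediate
15 | (R)-2,2-dimethyl-1,3-dioxolane-4-carbaldehyde | O=C[C@H]1COC(C)(C)O1 | starting material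
16 | (S)-4-ethynyl-2,2-dimethyl-1,3-dioxolane | C#C[C@H]1COC(C)(C)O1 | intermediate
17 | 2-[(4S)-2,2-dimethyl-1,3-dioxolan-4-yl]prop-2-enoic acid | C=C(C(=O)O)[C@H]1COC(C)(C)O1 | intermediate
18 | (1S,2R,4aS,8aS)-1-[3-(tert-butoxy)-3-oxoprop-1-en-2-yl]-4-methylidene-7-[(trityloxy)methyl]-1,2,3,4,4a,5,6,8a-octahydronaphthalen-2-yl 2-[(4S)-2,2-dimethyl-1,3-dioxolan-4-yl]prop-2-enoate | C=C(C(=O)OC(C)(C)C)[C@@H]1[C@H]2C=C(COC(c3ccccc3)(c3ccccc3)c3ccccc3)CC[C@@H]2C(=C)C[C@H]1OC(=O)C(=C)[C@H]1COC(C)(C)O1 | intermediate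
19 | (1S,2R,4aS,8aS)-4-methylidene-1-{3-oxo-3-[(trimethylsilyl)oxy]prop-1-en-2-yl}-7-[(trityloxy)methyl]-1,2,3,4,4a,5,6,8a-octahydronaphthalen-2-yl 2-[(4S)-2,2-dimethyl-1,3-dioxolan-4-yl]prop-2-enoate | C=C(C(=O)O[Si](C)(C)C)[C@@H]1[C@H]2C=C(COC(c3ccccc3)(c3ccccc3)c3ccccc3)CC[C@@H]2C(=C)C[C@H]1OC(=O)C(=C)[C@H]1COC(C)(C)O1 | intermediate (not isolated)
20 | 2-[(1S,2R,4aS,8aS)-2-{[(3S)-3,4-dihydroxy-2-methylidenebutanoyl]oxy}-7-(hydroxymethyl)-4-methylidene-1,2,3,4,4a,5,6,8a-octahydronaphthalen-1-yl]prop-2-enoic acid | C=C(C(=O)O)[C@@H]1[C@H]2C=C(CO)CC[C@@H]2C(=C)C[C@H]1OC(=O)C(=C)[C@H](O)CO | target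

Total step count: 11. Longest linear sequence: 7 steps (steps 3, 4, 5, 6, 7, 10 and 11, from 4).

Steps most likely to fail

Step 5. Poor enantioface discrimination in the migratory insertion of the diene would erode the enantiomeric purity of the annulated ester. The fallback sets out from 9 and 3 and replaces asymmetric catalysis by a resolution: the annulation is run with PPh3 as an achiral ligand, which should give 11 together with the (4aR,8aR)-enantiomer of 11 F1. The mixture is taken through steps 6 and 7, which pass through the enantiomer of acid 12 F2 in the flask and give the (1R,4aR,8aR)-enantiomer of ketone 13 F3 and the (1R,2S,4aR,8aR)-enantiomer of alcohol 14 F4 beside 13 and 14. Esterification with enantiopure 17 as in step 10 then gives 18 and the diastereomeric ester (1R,2S,4aR,8aR)-1-[3-(tert-butoxy)-3-oxoprop-1-en-2-yl]-4-methylidene-7-[(trityloxy)methyl]-1,2,3,4,4a,5,6,8a-octahydronaphthalen-2-yl 2-[(4S)-2,2-dimethyl-1,3-dioxolan-4-yl]prop-2-enoate F5. Chromatography separates the two esters and the route is rejoined at 18.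

Step 4. The titanium-mediated condensation may stall at the crowded tetrasubstituted alkene or lose the pyruvate to self-condensation. The fallback sets out from 7 and 8 and separates addition from elimination: a soft-enolisation aldol addition (MgBr2·OEt2, Et3N, CH2Cl2, 0 °C) should give the tertiary alcohol 4-tert-butyl 1-[2-(trimethylsilyl)ethyl] 2-(3-bromobut-3-enoyl)-3-hydroxy-3-methylbutanedioate F6. Mesylation and E1cB elimination (MsCl, Et3N, CH2Cl2, 0 °C) then dehydrate it, and the route is rejoined at 9.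

Step 9. Hydropalladation may lose regiocontrol (linear acid), or the acidic medium may strip the acetonide. The fallback sets out from 16 and builds the acid through a vinyl iodide: Markovnikov hydrosilylation ([Cp*Ru(MeCN)3]PF6, Et3SiH, CH2Cl2) should give triethyl{1-[(4R)-2,2-dimethyl-1,3-dioxolan-4-yl]ethenyl}silane F7. Iododesilylation (N-iodosuccinimide, MeCN) gives (4R)-4-(1-iodoethenyl)-2,2-dimethyl-1,3-dioxolane F8, and hydroxycarbonylation (Pd(OAc)2, PPh3, CO, H2O, Et3N, DMF) rejoins the route at 17.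

Further compounds
F1 | step 5 | 2-(trimethylsilyl)ethyl (4aR,8aR)-1-[3-(tert-butoxy)-3-oxoprop-1-en-2-yl]-4-methylidene-2-oxo-7-[(trityloxy)methyl]-1,2,3,4,4a,5,6,8a-octahydronaphthalene-1-carboxylate | C=C(C(=O)OC(C)(C)C)C1(C(=O)OCC[Si](C)(C)C)[C@@H]2C=C(COC(c3ccccc3)(c3ccccc3)c3ccccc3)CC[C@H]2C(=C)CC1=O
F2 | step 5 | (4aR,8aR)-1-[3-(tert-butoxy)-3-oxoprop-1-en-2-yl]-4-methylidene-2-oxo-7-[(trityloxy)methyl]-1,2,3,4,4a,5,6,8a-octahydronaphthalene-1-carboxylic acid | C=C(C(=O)OC(C)(C)C)C1(C(=O)O)[C@@H]2C=C(COC(c3ccccc3)(c3ccccc3)c3ccccc3)CC[C@H]2C(=C)CC1=O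
F3 | step 5 | tert-butyl 2-[(1R,4aR,8aR)-4-methylidene-2-oxo-7-[(trityloxy)methyl]-1,2,3,4,4a,5,6,8a-octahydronaphthalen-1-yl]prop-2-enoate | C=C(C(=O)OC(C)(C)C)[C@H]1[C@@H]2C=C(COC(c3ccccc3)(c3ccccc3)c3ccccc3)CC[C@H]2C(=C)CC1=O
F4 | step 5 | tert-butyl 2-[(1R,2S,4aR,8aR)-2-hydroxy-4-methylidene-7-[(trityloxy)methyl]-1,2,3,4,4a,5,6,8a-octahydronaphthalen-1-yl]prop-2-enoate | C=C(C(=O)OC(C)(C)C)[C@H]1[C@@H]2C=C(COC(c3ccccc3)(c3ccccc3)c3ccccc3)CC[C@H]2C(=C)C[C@@H]1O
F5 | step 5 | (1R,2S,4aR,8aR)-1-[3-(tert-butoxy)-3-oxoprop-1-en-2-yl]-4-methylidene-7-[(trityloxy)methyl]-1,2,3,4,4a,5,6,8a-octahydronaphthalen-2-yl 2-[(4S)-2,2-dimethyl-1,3-dioxolan-4-yl]prop-2-enoate | C=C(C(=O)OC(C)(C)C)[C@H]1[C@@H]2C=C(COC(c3ccccc3)(c3ccccc3)c3ccccc3)CC[C@H]2C(=C)C[C@@H]1OC(=O)C(=C)[C@H]1COC(C)(C)O1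
F6 | step 4 | 4-tert-butyl 1-[2-(trimethylsilyl)ethyl] 2-(3-bromobut-3-enoyl)-3-hydroxy-3-methylbutanedioate (diastereomer mixture) | C=C(Br)CC(=O)C(C(=O)OCC[Si](C)(C)C)C(C)(O)C(=O)OC(C)(C)C
F7 | step 9 | triethyl{1-[(4R)-2,2-dimethyl-1,3-dioxolan-4-yl]ethenyl}silane | C=C([Si](CC)(CC)CC)[C@H]1COC(C)(C)O1
F8 | step 9 | (4R)-4-(1-iodoethenyl)-2,2-dimethyl-1,3-dioxolane | C=C(I)[C@H]1COC(C)(C)O1
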